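Ring A is traced back to 2-(2-bromophenoxy)cyclohexane-1,3-dione, which is opened at C1–C2 to the acyclic keto ester methyl 6-(2-bromophenoxy)-5-oxohexanoate, with the aryl ether oxygen already in place. A single base-mediated Claisen closure forms C1–C2 and ring A with oxygen on both C1 and C3. The feature exploited is that in ring A the ether carbon C2 lies between C1 (OH) and C3 (Br): these are the two equivalent carbonyl carbons of the dione, so converting either one into a vinylic bromide and aromatizing places the C3 bromine, which electrophilic bromination could not deliver; C4 and C6 are brominated last under control of the phenol.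

Key step: step 3

Remark: ring A is numbered C1 (OH), C2 (O-aryl), C3 (Br), C4 (Br), C5 (H), C6 (Br) and ring B is the 2-bromophenyl ring; the target has no stereocentre, and dione 7 is drawn as the diketo tautomer although it should exist largely as the enol.

Step 1
Reactants: 1 methyl 5-chloro-5-oxopentanoate; 2 trimethylsilyldiazomethane
Product: 4 methyl 6-bromo-5-oxohexanoate, via diazoketone 3 (not isolated)
Conditions: TMSCHN2, THF/MeCN (1:1), 0 °C to rt; then 48% aq. HBr, 0 °C
Reagents that add atoms: hydrogen bromide, Br
Why: C-acylation of the diazoalkane by the acid chloride with loss of the silyl group (Arndt–Eistert-type diazoketone synthesis) should give diazoketone 3, which HBr protonates and bromide then substitutes with loss of N2 to give the bromomethyl ketone, while the methyl ester should survive the short exposure to cold acid.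

Step 2
Reactants: 4 methyl 6-bromo-5-oxohexanoate; 5 2-bromophenol
Product: 6 methyl 6-(2-bromophenoxy)-5-oxohexanoate
Conditions: K2CO3, acetone, rt
Reagents that add atoms: none
Why: In this Williamson ether synthesis the phenoxide should displace the primary bromide of the α-bromo ketone in a fast SN2 reaction, and the ester, the ketone and the aryl bromide are inert to mild carbonate base.

Step 3
Reactants: 6 methyl 6-(2-bromophenoxy)-5-oxohexanoate
Product: 7 2-(2-bromophenoxy)cyclohexane-1,3-dione
Conditions: KOtBu (2.2 equiv), THF (0.05 M), 0 °C to rt; then 1 M HCl
Reagents that add atoms: none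
Why: tert-Butoxide reversibly deprotonates the hexanoate C6 methylene of 6, which lies between the ketone and the aryloxy oxygen and is the most acidic C–H, and this enolate carbon (the future C2 of ring A) adds to the ester carbonyl (the future C1), methoxide is expelled and the C1–C2 bond is formed. The closest known reaction type is the intramolecular Claisen (Dieckmann-type) condensation that converts 5-oxoalkanoate esters into cyclohexane-1,3-diones. Ring A closes in the 6-(enolendo)-exo-trig mode, an allowed closure for a ketone enolate attacking an exocyclic ester carbonyl. No stereocentre is created, because C2 of the product belongs to an enolised, symmetric 1,3-dione. The step needs regioselectivity among the possible enolates and preference for cyclisation over intermolecular condensation: the enolates at hexanoate C4 and C2 could only close four-membered rings and revert by proton exchange, dilution disfavours bimolecular aldol or Claisen reactions, and deprotonation of the acidic dione by the excess base makes the closure effectively irreversible. The aryl ether and the aryl bromide should be inert to KOtBu in THF at or below room temperature.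

Step 4
Reactants: 7 2-(2-bromophenoxy)cyclohexane-1,3-dione
Product: 8 3-bromo-2-(2-bromophenoxy)cyclohex-2-en-1-one
Conditions: (COBr)2, DMF (cat.), CH2Cl2, 0 °C to rt
Reagents that add atoms: oxalyl bromide, O=C(Br)C(=O)Br
Why: DMF-catalysed activation of the enol oxygen followed by addition–elimination of bromide at the vinylogous acyl carbon is the standard conversion of a cyclic 1,3-dione into a 3-bromoenone, and because both carbonyls of 7 are equivalent only one bromoenone can form.

Step 5
Reactants: 8 3-bromo-2-(2-bromophenoxy)cyclohex-2-en-1-one
Product: 11 3-bromo-2-(2-bromophenoxy)phenol, via bromo enone 9 (not isolated), via dienone tautomer 10 (not isolated)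
Conditions: LiN(SiMe3)2, THF, −78 °C; Br2, −78 °C; then crude 9, Li2CO3, LiBr, DMF, 110 °C
Reagents that add atoms: none
Why: Kinetic deprotonation at C6 should give the cross-conjugated lithium enolate, which Br2 brominates at C6, and E2 loss of HBr with Li2CO3/LiBr then gives dienone 10, whose tautomerisation to the phenol is driven by aromaticity (α'-bromination–dehydrobromination of a cyclohexenone); any bromide exchange at C3 would be degenerate.

Step 6
Reactants: 11 3-bromo-2-(2-bromophenoxy)phenol
Product: 13 3,4,6-tribromo-2-(2-bromophenoxy)phenol (target), via monobromophenol 12 (not isolated)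
Conditions: Br2 (2.05 equiv), CH2Cl2, 0 °C
Reagents that add atoms: bromine, BrBr
Why: In this electrophilic aromatic bromination the free hydroxyl directs to its para position C4 and to the only free ortho position C6 (C2 is blocked), the phenol ring A is far more reactive than the bromine-deactivated aryl ether ring B, and ring A is deactivated after two substitutions, so a stoichiometric amount of Br2 at low temperature should stop at the target.

Compound list
1 | methyl 5-chloro-5-oxopentanoate | COC(=O)CCCC(=O)Cl | starting material
2 | trimethylsilyldiazomethane | C[Si](C)(C)C=[N+]=[N-] | starting material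
3 | methyl 6-diazo-5-oxohexanoate | COC(=O)CCCC(=O)C=[N+]=[N-] | intermediate (not isolated)
4 | methyl 6-bromo-5-oxohexanoate | COC(=O)CCCC(=O)CBr | intermediate
5 | 2-bromophenol | Oc1ccccc1Br | starting material
6 | methyl 6-(2-bromophenoxy)-5-oxohexanoate | COC(=O)CCCC(=O)COc1ccccc1Br | intermediate
7 | 2-(2-bromophenoxy)cyclohexane-1,3-dione | O=C1CCCC(=O)C1Oc1ccccc1Br | intermediate
8 | 3-bromo-2-(2-bromophenoxy)cyclohex-2-en-1-one | O=C1CCCC(Br)=C1Oc1ccccc1Br | intermediate
9 | 3,6-dibromo-2-(2-bromophenoxy)cyclohex-2-en-1-one (racemic) | O=C1C(Br)CCC(Br)=C1Oc1ccccc1Br | intermediate (not isolated)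
10 | 3-bromo-2-(2-bromophenoxy)cyclohexa-2,5-dien-1-one | O=C1C=CCC(Br)=C1Oc1ccccc1Br | intermediate (not isolated)
11 | 3-bromo-2-(2-bromophenoxy)phenol | Oc1cccc(Br)c1Oc1ccccc1Br | intermediate
12 | 3,4-dibromo-2-(2-bromophenoxy)phenol | Oc1ccc(Br)c(Br)c1Oc1ccccc1Br | intermediate (not isolated)
13 | 3,4,6-tribromo-2-(2-bromophenoxy)phenol | Oc1c(Br)cc(Br)c(Br)c1Oc1ccccc1Br | target

Total step count: 6. Longest linear sequence: 6 steps (1 to 13); 2-bromophenol 5 enters at step 2.

Steps most likely to fail

Step 3 (key step). Intermolecular aldol or Claisen condensation of the keto ester could outrun ring closure, or the product could be cleaved again by alkoxide (retro-Claisen) before it is locked as its enolate. Fallback: setting out from 2-bromophenol 5, purchased cyclohexane-1,3-dione F1 would be converted by diazo transfer (4-acetamidobenzenesulfonyl azide, Et3N, MeCN) into 2-diazocyclohexane-1,3-dione F2. Decomposition of F2 with catalytic Rh2(OAc)4 in the presence of 5 (CH2Cl2 or benzene, warming) should give the dione by O–H insertion of the rhodium carbenoid, and the route is rejoined at 7.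

Step 5. Deprotonation could occur at C4 instead of C6, the enolate could be brominated twice, or the dehydrobromination could be slow and accompanied by decomposition of the vinylogous acyl bromide. Fallback: setting out from 8, enol silylation (LiN(SiMe3)2, Me3SiCl, THF, −78 °C) should give the silyloxy diene {[4-bromo-3-(2-bromophenoxy)cyclohexa-1,3-dien-2-yl]oxy}trimethylsilane F3. Dehydrogenation of this cyclohexa-1,3-diene with DDQ (CH2Cl2, rt), by hydride abstraction and proton loss, should give the aryl silyl ether [3-bromo-2-(2-bromophenoxy)phenoxy]trimethylsilane F4, which dilute HCl in MeOH cleaves to rejoin the route at 11. No bromine has to be put on and taken off, and the regioisomeric dienol ether from deprotonation at C4 would be oxidised to the same arene.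

Step 6. Ring selectivity could be lost: the second, slower substitution ortho to the hydroxyl at C6 may compete with bromination of ring B para to the ether oxygen, or the reaction may stall at the monobromide. Fallback: setting out from 8, two consecutive enolisation–bromination cycles at C6 (LiN(SiMe3)2 then Br2, THF, −78 °C, twice) should give 3,6,6-tribromo-2-(2-bromophenoxy)cyclohex-2-en-1-one F5. Dehydrobromination with Li2CO3/LiBr in DMF and tautomerisation should then give 3,6-dibromo-2-(2-bromophenoxy)phenol F6, which already carries the C6 bromine. A single fast para-bromination at C4 (NBS, one equivalent, MeCN, 0 °C) rejoins the route at the target 13.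

Further compounds
F1 | step 3 | cyclohexane-1,3-dione | O=C1CCCC(=O)C1
F2 | step 3 | 2-diazocyclohexane-1,3-dione | O=C1CCCC(=O)C1=[N+]=[N-]
F3 | step 5 | {[4-bromo-3-(2-bromophenoxy)cyclohexa-1,3-dien-2-yl]oxy}trimethylsilane | C[Si](C)(C)OC1=CCCC(Br)=C1Oc1ccccc1Br
F4 | step 5 | [3-bromo-2-(2-bromophenoxy)phenoxy]trimethylsilane | C[Si](C)(C)Oc1cccc(Br)c1Oc1ccccc1Br
F5 | step 6 | 3,6,6-tribromo-2-(2-bromophenoxy)cyclohex-2-en-1-one | O=C1C(Br)(Br)CCC(Br)=C1Oc1ccccc1Br
F6 | step 6 | 3,6-dibromo-2-(2-bromophenoxy)phenol | Oc1c(Br)ccc(Br)c1Oc1ccccc1Br
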